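**Retrosynthetic overview**

1. The target comes from its allylic TBS ether. No ring is built: the butenolide, the only ring, is bought as 3-bromofuran-2(5H)-one and attached to a terminal alkene by B-alkyl Suzuki coupling.
2. The (Z)-CH=C(CH3)CH2O unit comes from a Z-selective Wittig reaction of a three-carbon phosphonium arm with TBSOCH2COCH3.
3. Both arms come from one C2-symmetric diene, (2R,6R)-2,6-diallylheptane-1,7-diyl diacetate, whose two homotopic allyl groups are told apart by mono-hydrobromination.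
4. Both stereocentres and both C–C bonds to the arms come from a double Ireland–Claisen rearrangement of the heptanedioate of (S)-but-3-en-2-ol (C–O to C–C chirality transfer), followed by reduction, acetylation and ethenolysis.

Assumption: (2S)-but-3-en-2-ol (≥98% ee), heptanedioyl dichloride, 1-(tert-butyldimethylsilyloxy)propan-2-one and 3-bromofuran-2(5H)-one are bought as catalogue chemicals.

**Route**

Step 1
Reactants: 1 (2S)-but-3-en-2-ol (2.2 equiv); 2 heptanedioyl dichloride
Product: 3 bis[(2S)-but-3-en-2-yl] heptanedioate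
Conditions: pyridine (2.5 equiv), DMAP (5 mol %), CH2Cl2, 0 °C → rt
Reagents that add atoms: none
Why: DMAP-catalysed nucleophilic acyl substitution (esterification) that does not break the carbinol C–O bond, so both (S) centres are carried over unchanged.

Step 2
Reactants: 3 bis[(2S)-but-3-en-2-yl] heptanedioate
Product: 6 (2R,6R)-2,6-bis[(2E)-but-2-en-1-yl]heptanedioic acid, via bis(silyl ketene acetal) 4 (not isolated), via bis(trimethylsilyl) ester 5 (not isolated)
Conditions: LiN(i-Pr)2 (2.5 equiv), Me3SiCl/Et3N (premixed, internal quench), THF, −78 °C, slow addition of 3; then rt → 55 °C, 3 h; 1 M HCl; acid–base extraction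
Reagents that add atoms: none
Why: Double Ireland–Claisen [3,3]-sigmatropic rearrangement in which kinetic deprotonation in THF gives the E(O)-enolate (chain cis to the allyloxy oxygen), trapped at once as 4, and the chair transition state with the carbinol methyl equatorial forms each new C–C bond suprafacially, so each (S) C–O centre becomes an (R) α-carbon and an E alkene.

Step 3
Reactants: 6 (2R,6R)-2,6-bis[(2E)-but-2-en-1-yl]heptanedioic acid
Product: 7 (2R,6R)-2,6-bis[(2E)-but-2-en-1-yl]heptane-1,7-diol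
Conditions: LiAlH4 (3 equiv), THF, 0 °C → reflux; Fieser work-up
Reagents that add atoms: none
Why: Hydride reduction of both carboxylic acids to primary alcohols, which leaves the isolated alkenes alone and does not epimerise the α-centres because they sit next to carboxylates.

Step 4
Reactants: 7 (2R,6R)-2,6-bis[(2E)-but-2-en-1-yl]heptane-1,7-diol
Product: 8 (2R,6R)-2,6-bis[(2E)-but-2-en-1-yl]heptane-1,7-diyl diacetate
Conditions: Ac2O, pyridine, DMAP (cat.), CH2Cl2, rt
Reagents that add atoms: acetic anhydride, CC(=O)OC(C)=O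
Why: DMAP-catalysed O-acetylation of both primary alcohols installs the two acetates of the target before any other hydroxyl exists.

Step 5
Reactants: 8 (2R,6R)-2,6-bis[(2E)-but-2-en-1-yl]heptane-1,7-diyl diacetate
Product: 9 (2R,6R)-2,6-di(prop-2-en-1-yl)heptane-1,7-diyl diacetate
Conditions: ethylene (5 bar), second-generation Hoveyda–Grubbs catalyst RuCl2(=CH-C6H4-2-OiPr)(H2IMes) (3 mol %), 1,4-benzoquinone (10 mol %), CH2Cl2, 40 °C
Reagents that add atoms: ethylene, C=C
Why: Ethenolysis (olefin cross-metathesis with excess ethylene) trims each internal crotyl alkene to a terminal allyl group with loss of propene, without touching the homoallylic stereocentres.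

Step 6
Reactants: 9 (2R,6R)-2,6-di(prop-2-en-1-yl)heptane-1,7-diyl diacetate
Product: 10 (2R,6R)-2-(3-bromopropyl)-6-(prop-2-en-1-yl)heptane-1,7-diyl diacetate
Conditions: HBr (gas, metered, 0.7 equiv), (PhCO2)2 (2 mol %), hν, hexane, 0 °C; chromatography on AgNO3–SiO2; recovered 9 recycled
Reagents that add atoms: hydrogen bromide, Br
Why: Radical-chain anti-Markovnikov (Kharasch) hydrobromination puts bromine on the terminal carbon, and because the two allyl groups of C2-symmetric 9 are homotopic, mono-addition gives one compound (about 45%, with about 40% of 9 recovered at this stoichiometry).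

Step 7
Reactants: 10 (2R,6R)-2-(3-bromopropyl)-6-(prop-2-en-1-yl)heptane-1,7-diyl diacetate
Product: 11 [(4R,8R)-4,8-bis(acetyloxymethyl)undec-10-en-1-yl]triphenylphosphonium bromide
Conditions: PPh3 (1.5 equiv), MeCN, reflux, 36 h
Reagents that add atoms: triphenylphosphine, c1ccc(cc1)P(c1ccccc1)c1ccccc1
Why: SN2 quaternisation of triphenylphosphine by the primary bromide, under neutral conditions that the acetates and the alkene tolerate.

Step 8
Reactants: 11 [(4R,8R)-4,8-bis(acetyloxymethyl)undec-10-en-1-yl]triphenylphosphonium bromide; 12 1-{[tert-butyl(dimethyl)silyl]oxy}propan-2-one (1.5 equiv)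
Product: 14 (2R,6R)-2-[(3Z)-5-{[tert-butyl(dimethyl)silyl]oxy}-4-methylpent-3-en-1-yl]-6-(prop-2-en-1-yl)heptane-1,7-diyl diacetate, via phosphonium ylide 13 (not isolated)
Conditions: NaN(SiMe3)2 (1.0 equiv), THF, −78 °C, 30 min; then 12, −78 °C → rt
Reagents that add atoms: none
Why: Wittig olefination of a non-stabilised ylide with an α-silyloxy ketone (Still's Z-selective variant), in which the kinetically formed oxaphosphetane places the ylide chain cis to CH2OTBS and gives the (Z)-trisubstituted alkene, the phosphonium α-CH being much more acidic than the acetate α-CH so that one equivalent of base forms only the ylide.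

Step 9
Reactants: 14 (2R,6R)-2-[(3Z)-5-{[tert-butyl(dimethyl)silyl]oxy}-4-methylpent-3-en-1-yl]-6-(prop-2-en-1-yl)heptane-1,7-diyl diacetate; 15 3-bromofuran-2(5H)-one (1.5 equiv)
Product: 17 (2R,6R)-2-[(3Z)-5-{[tert-butyl(dimethyl)silyl]oxy}-4-methylpent-3-en-1-yl]-6-[3-(2-oxo-2,5-dihydrofuran-3-yl)propyl]heptane-1,7-diyl diacetate, via alkylborane 16 (not isolated)
Conditions: 9-BBN (1.3 equiv), THF, 0 °C → rt; then 15, Pd(dppf)Cl2 (5 mol %), AsPh3 (10 mol %), Cs2CO3 (3 equiv), DMF/H2O, rt
Reagents that add atoms: none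
Why: Anti-Markovnikov hydroboration of the monosubstituted alkene with 9-BBN (the trisubstituted alkene and the esters do not react) followed by B-alkyl Suzuki–Miyaura coupling with the α-bromo butenolide forms the C(sp3)–C(sp2) bond and brings in the lactone ring intact.

Step 10
Reactants: 17 (2R,6R)-2-[(3Z)-5-{[tert-butyl(dimethyl)silyl]oxy}-4-methylpent-3-en-1-yl]-6-[3-(2-oxo-2,5-dihydrofuran-3-yl)propyl]heptane-1,7-diyl diacetate
Product: 18 (2R,6R)-2-[(3Z)-5-hydroxy-4-methylpent-3-en-1-yl]-6-[3-(2-oxo-2,5-dihydrofuran-3-yl)propyl]heptane-1,7-diyl diacetate (CNP0139404.2)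
Conditions: HF·pyridine, pyridine, THF, 0 °C → rt
Reagents that add atoms: none
Why: Buffered fluoride desilylation cleaves the primary allylic TBS ether without touching the acetates, the butenolide or the alkene geometry.

**Compound list**

1 | (2S)-but-3-en-2-ol | C[C@H](O)C=C | starting material
2 | heptanedioyl dichloride (pimeloyl chloride) | O=C(Cl)CCCCCC(=O)Cl | starting material
3 | bis[(2S)-but-3-en-2-yl] heptanedioate | C=C[C@H](C)OC(=O)CCCCCC(=O)O[C@@H](C)C=C | intermediate
4 | (1E,6E)-1,7-bis{[(2S)-but-3-en-2-yl]oxy}-1,7-bis[(trimethylsilyl)oxy]hepta-1,6-diene | C=C[C@H](C)O/C(O[Si](C)(C)C)=C\CCC/C=C(/O[Si](C)(C)C)O[C@@H](C)C=C | intermediate (not isolated)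
5 | bis(trimethylsilyl) (2R,6R)-2,6-bis[(2E)-but-2-en-1-yl]heptanedioate | C[Si](C)(C)OC(=O)[C@@H](C/C=C/C)CCC[C@H](C/C=C/C)C(=O)O[Si](C)(C)C | intermediate (not isolated)
6 | (2R,6R)-2,6-bis[(2E)-but-2-en-1-yl]heptanedioic acid | OC(=O)[C@@H](C/C=C/C)CCC[C@H](C/C=C/C)C(=O)O | intermediate
7 | (2R,6R)-2,6-bis[(2E)-but-2-en-1-yl]heptane-1,7-diol | OC[C@@H](C/C=C/C)CCC[C@H](C/C=C/C)CO | intermediate
8 | (2R,6R)-2,6-bis[(2E)-but-2-en-1-yl]heptane-1,7-diyl diacetate | CC(=O)OC[C@@H](C/C=C/C)CCC[C@H](C/C=C/C)COC(C)=O | intermediate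
9 | (2R,6R)-2,6-di(prop-2-en-1-yl)heptane-1,7-diyl diacetate | CC(=O)OC[C@@H](CC=C)CCC[C@H](CC=C)COC(C)=O | intermediate
10 | (2R,6R)-2-(3-bromopropyl)-6-(prop-2-en-1-yl)heptane-1,7-diyl diacetate | CC(=O)OC[C@@H](CC=C)CCC[C@H](CCCBr)COC(C)=O | intermediate
11 | [(4R,8R)-4,8-bis(acetyloxymethyl)undec-10-en-1-yl]triphenylphosphonium bromide | CC(=O)OC[C@@H](CC=C)CCC[C@H](CCC[P+](c1ccccc1)(c1ccccc1)c1ccccc1)COC(C)=O.[Br-] | intermediate
12 | 1-{[tert-butyl(dimethyl)silyl]oxy}propan-2-one | CC(=O)CO[Si](C)(C)C(C)(C)C | starting material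
13 | [(4R,8R)-4,8-bis(acetyloxymethyl)undec-10-en-1-ylidene]triphenyl-λ5-phosphane | CC(=O)OC[C@@H](CC=C)CCC[C@H](CCC=P(c1ccccc1)(c1ccccc1)c1ccccc1)COC(C)=O | intermediate (not isolated)
14 | (2R,6R)-2-[(3Z)-5-{[tert-butyl(dimethyl)silyl]oxy}-4-methylpent-3-en-1-yl]-6-(prop-2-en-1-yl)heptane-1,7-diyl diacetate | CC(=O)OC[C@@H](CC=C)CCC[C@H](CC/C=C(/C)CO[Si](C)(C)C(C)(C)C)COC(C)=O | intermediate
15 | 3-bromofuran-2(5H)-one | O=C1OCC=C1Br | starting material
16 | B-alkyl-9-borabicyclo[3.3.1]nonane from 14 (boron on the terminal carbon of the former allyl group; both stereocentres and the Z alkene as in 14) | CC(=O)OC[C@@H](CCCB1C2CCCC1CCC2)CCC[C@H](CC/C=C(/C)CO[Si](C)(C)C(C)(C)C)COC(C)=O | intermediate (not isolated)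
17 | (2R,6R)-2-[(3Z)-5-{[tert-butyl(dimethyl)silyl]oxy}-4-methylpent-3-en-1-yl]-6-[3-(2-oxo-2,5-dihydrofuran-3-yl)propyl]heptane-1,7-diyl diacetate | CC(=O)OC[C@@H](CCCC1=CCOC1=O)CCC[C@H](CC/C=C(/C)CO[Si](C)(C)C(C)(C)C)COC(C)=O | intermediate
18 | (2R,6R)-2-[(3Z)-5-hydroxy-4-methylpent-3-en-1-yl]-6-[3-(2-oxo-2,5-dihydrofuran-3-yl)propyl]heptane-1,7-diyl diacetate | CC(=O)OC[C@@H](CCCC1=CCOC1=O)CCC[C@H](CC/C=C(/C)CO)COC(C)=O | target

**Step count and weak points**

Total step count: 10. Longest linear sequence: 10 steps (1 and 2 to 18); 12 and 15 are bought and enter directly.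

The three steps most likely to fail:

Step 2 (double Ireland–Claisen). The mono-enolate of a 1,7-diester can undergo Dieckmann cyclisation before it is silylated. Each new centre is also only as pure as the enolate geometry (about 94:6 expected), so about 11% of the (2R,6S) diastereomer would form. It is hard to remove because the centres are remote, although the (2R,6R) material itself is then almost enantiopure. Fallback, setting out from 1 and 2 and coming back at 7: 2 and Me2NH give N,N,N',N'-tetramethylheptanediamide F1. Me2SO4 (70 °C) gives the bis(imidate) methyl sulfate salt F2, and NaOMe/MeOH converts it into the bis(amide dimethyl acetal) F3. Heating F3 with 1 (xylene, 140 °C, MeOH distilled off) forms the bis(ketene N,O-acetal) F4, in which allylic strain against NMe2 holds the chain cis to the allyloxy oxygen without any base. F4 rearranges in the same pot (Eschenmoser–Claisen, same chair and same sense of transfer as in step 2) to the bisamide F5. LiH2NBH3 (THF, 0 °C → rt) reduces F5 to diol 7.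

Step 8 (Wittig). The ylide may be acylated by the acetates, ketone 12 may be enolised by the ylide, and Z:E may fall below about 10:1. Fallback, setting out from 10 and coming back at 14: Me3NO in DMSO oxidises 10 (Ganem oxidation) to the aldehyde F6. The preformed ylide Ph3P=C(I)CH3 (ethyltriphenylphosphonium iodide, n-BuLi, I2, then NaN(SiMe3)2, THF, −78 °C) converts F6 into the (Z)-vinyl iodide F7. Stille coupling with Bu3SnCH2OH (Pd(PPh3)4, toluene, 80 °C) replaces iodine by CH2OH with retention and gives the allylic alcohol F8. TBSCl/imidazole (DMF, rt) returns 14.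

Step 9 (B-alkyl Suzuki coupling). 15 is base-sensitive (γ-deprotonation, ring opening), transmetalation of the alkylborane may be slow, and the acetates may suffer in aqueous carbonate. Fallback, setting out from 14 and coming back at 17: the same hydroboration (alkylborane 16) is worked up oxidatively (NaBO3·4H2O) to the primary alcohol F9. I2/PPh3/imidazole gives the primary iodide F10. The lithium enolate of 3-(phenylsulfanyl)oxolan-2-one (LiN(SiMe3)2, THF/HMPA, −78 °C → rt) is alkylated by F10 to the α-phenylsulfanyl lactone F11 (both epimers at the new quaternary carbon, which does not matter). NaIO4 (MeOH/H2O, 0 °C) gives the sulfoxide F12, and thermal syn-elimination (toluene, 110 °C, CaCO3) gives the endocyclic butenolide 17.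

**Further compounds**

F1 | step 2 | N,N,N',N'-tetramethylheptanediamide | CN(C)C(=O)CCCCCC(=O)N(C)C
F2 | step 2 | 1,7-dimethoxy-N,N,N',N'-tetramethylheptane-1,7-diiminium bis(methyl sulfate) | COC(CCCCCC(OC)=[N+](C)C)=[N+](C)C.COS(=O)(=O)[O-].COS(=O)(=O)[O-]
F3 | step 2 | 1,1,7,7-tetramethoxy-N,N,N',N'-tetramethylheptane-1,7-diamine | COC(OC)(CCCCCC(OC)(OC)N(C)C)N(C)C
F4 | step 2 | (1Z,6Z)-1,7-bis{[(2S)-but-3-en-2-yl]oxy}-N,N,N',N'-tetramethylhepta-1,6-diene-1,7-diamine | C=C[C@H](C)O/C(N(C)C)=C\CCC/C=C(/N(C)C)O[C@@H](C)C=C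
F5 | step 2 | (2R,6R)-2,6-bis[(2E)-but-2-en-1-yl]-N,N,N',N'-tetramethylheptanediamide | CN(C)C(=O)[C@@H](C/C=C/C)CCC[C@H](C/C=C/C)C(=O)N(C)C
F6 | step 8 | (2R,6R)-2-(3-oxopropyl)-6-(prop-2-en-1-yl)heptane-1,7-diyl diacetate | CC(=O)OC[C@@H](CC=C)CCC[C@H](CCC=O)COC(C)=O
F7 | step 8 | (2R,6R)-2-[(3Z)-4-iodopent-3-en-1-yl]-6-(prop-2-en-1-yl)heptane-1,7-diyl diacetate | CC(=O)OC[C@@H](CC=C)CCC[C@H](CC/C=C(/C)I)COC(C)=O
F8 | step 8 | (2R,6R)-2-[(3Z)-5-hydroxy-4-methylpent-3-en-1-yl]-6-(prop-2-en-1-yl)heptane-1,7-diyl diacetate | CC(=O)OC[C@@H](CC=C)CCC[C@H](CC/C=C(/C)CO)COC(C)=O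
F9 | step 9 | (2R,6R)-2-[(3Z)-5-{[tert-butyl(dimethyl)silyl]oxy}-4-methylpent-3-en-1-yl]-6-(3-hydroxypropyl)heptane-1,7-diyl diacetate | CC(=O)OC[C@@H](CCCO)CCC[C@H](CC/C=C(/C)CO[Si](C)(C)C(C)(C)C)COC(C)=O
F10 | step 9 | (2R,6R)-2-[(3Z)-5-{[tert-butyl(dimethyl)silyl]oxy}-4-methylpent-3-en-1-yl]-6-(3-iodopropyl)heptane-1,7-diyl diacetate | CC(=O)OC[C@@H](CCCI)CCC[C@H](CC/C=C(/C)CO[Si](C)(C)C(C)(C)C)COC(C)=O
F11 | step 9 | (2R,6R)-2-[(3Z)-5-{[tert-butyl(dimethyl)silyl]oxy}-4-methylpent-3-en-1-yl]-6-{3-[2-oxo-3-(phenylsulfanyl)oxolan-3-yl]propyl}heptane-1,7-diyl diacetate (both epimers at the sulfur-bearing carbon) | CC(=O)OC[C@@H](CCCC1(Sc2ccccc2)CCOC1=O)CCC[C@H](CC/C=C(/C)CO[Si](C)(C)C(C)(C)C)COC(C)=O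
F12 | step 9 | (2R,6R)-2-[(3Z)-5-{[tert-butyl(dimethyl)silyl]oxy}-4-methylpent-3-en-1-yl]-6-{3-[3-(benzenesulfinyl)-2-oxooxolan-3-yl]propyl}heptane-1,7-diyl diacetate (mixture of isomers at carbon and sulfur) | CC(=O)OC[C@@H](CCCC1(S(=O)c2ccccc2)CCOC1=O)CCC[C@H](CC/C=C(/C)CO[Si](C)(C)C(C)(C)C)COC(C)=O
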